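The earlier runs and the new flask stem from a simulated flask with made-up constants; the scatter is artificial.

Product is what you can count, and each unit of it took up one unit of partner, so the readings work as a ledger of where the partner went.

| flask | starting material | partner | product | time |
|---|---|---|---|---|
| ochre | 200 mM | 220 mM |  |  |
| green | 100 mM | 120 mM |  |  |
| grey | 200 mM | 220 mM | 100 mM |  |
| violet | 200 mM | 110 mM |  |  |
| red | 600 mM | 220 mM |  | 37 min |

| run | time / min | [product] / mM |
|---|---|---|
| ochre run | 7.4 | 53.3 |
| ochre run | 15 | 74.2 |
| ochre run | 22 | 85.1 |
| ochre run | 30 | 91.0 |
| ochre run | 37 | 96.2 |
| green run | 7.4 | 19.2 |
| green run | 15 | 31.2 |
| green run | 22 | 35.2 |
| green run | 30 | 40.7 |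
| green run | 37 | 39.8 |
| grey run | 7.4 | 152.1 |
| grey run | 15 | 178.1 |
| grey run | 22 | 188.8 |
| grey run | 30 | 193.5 |
| grey run | 37 | 193.9 |
| violet run | 7.4 | 31.6 |
| violet run | 15 | 39.8 |
| violet run | 22 | 47.7 |
| violet run | 30 | 43.9 |
| violet run | 37 | 48.6 |

(readings scatter by 2 mM)

1. the exponent of [partner] in the starting rate at the charge of the ochre run (at the point where two percent of the starting material have become product)
2. the exponent of [starting material] in the starting rate at the charge of the ochre run (at the point where two percent of the starting material have become product) (one fixed amount of product, the same in the runs compared)
3. product in the red run at 37 min, as a share of the starting material charged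

- Overall: starting material + partner -> product.
- Constant volume, constant temperature.
- Bound and free are read together.
- "The second partner" is partner.
- An order is taken over about fifteen percent of the charge, up and down.

Take the rates in order, on a scale of powers of ten. On the fast rung the ochre readings give 7.20 mM/min on average up to 7.4 min, while on the slow rung, between 30 min and 37 min, they give 0.743 mM/min, about ten times slower, although subtraction from the last ochre reading still shows 0.104 M of starting material and 0.124 M of partner not in product. The grey flask has made 0.0939 M beyond its added product by 37 min, close to the 96.2 mM of the ochre flask, so within the scatter added product changes little. The violet flask, with half the partner of the ochre flask, reads half its product at the last reading, which reads as a power of 0.985 in partner.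

My reckoning is that partner has two exits, one into product and one elsewhere. So I carry the odds ω, a selectivity factor: product at the last reading over partner charged but not in product. The ochre flask gives 0.777 and the violet flask 0.792, so between these two flasks, at one charge of starting material, the partner charge moves ω by little, while the green flask, with half the starting material and also a different partner charge of 120 mM, gives 0.496, and on the strength of the ochre and violet pair I put that change on starting material. The slope of log ω against log [starting material], the odds exponent m, is 0.647. Assuming the other exit ignores starting material, I take m as the starting-rate exponent of starting material and 0.985 as that of partner. In the red flask, where partner is the limiting reagent at 220 mM against 600 mM, the charge of starting material is 3.00 times that of the ochre flask, so, carrying the power beyond the charges measured, I estimate ω at 1.58 at 37 min, which in my reckoning gives 135 mM of product, or 22.5% of the starting material.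

The forecast, to which the early flattening suggests that “the active agent dies”, gives 0.8 and 0.7 for the exponents, against my 0.985 and 0.647, and 22% for the red flask, against my 22.5%.

The red flask gives 22.4% of its starting material as product at 37 min, while the fit with main steps alone puts it at 33.4%, and at the charge of the ochre flask the exponents are 1.0 in partner and 0.57 in starting material.

    starting material + partner → product (1.476 /M/min)
    2 starting material ⇌ idle substrate dimer, settled at all times (68.80 /M)
    partner → lost reagent (0.05442 /min)

Now put m, read from end products, to an early rate in the green flask: scaling the ochre rate of 11 mM/min by the power m of the starting-material ratio and by the partner ratio predicts 3.73 mM/min, and the green flask, at the same amount of product made, runs at 3.7 mM/min.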